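**Strategy**

In ring B the C8 ketone and the C11 tertiary carbinol sit on either side of C7; this β-hydroxy ketone is treated as a masked 2-isoxazoline. Everything rests on cutting C7–C8 and O–C11: a nitrile oxide at C8, made from an aldoxime, adds intramolecularly across the C7=C11 prenyl alkene and closes ring B and the isoxazoline ring in one operation, fixing the trans-decalin. The precursor is a fully oxygenated ring A cyclohexane (C3–OTBS, C4–OAc) carrying trans-diequatorial prenyl (C5) and oximinoethyl (C10) arms, built by an enantioselective Diels–Alder reaction. N–O hydrogenolysis, C6–C7 dehydrogenation and late C3 acylation with the epoxy acid finish the synthesis.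

Key step: step 12

Numbering: eudesmane numbering of the target is used for all ring compounds (ring A: C1–C5 and C10; ring B: C5–C10; C11 is the carbinol carbon).

Assumption: the oxazaborolidinium-catalysed Diels–Alder reaction of the α-methyl enal 5 follows the usual formyl C–H···O binding model, so the (R)-catalyst directs the diene to the Si face at the α-carbon (C10); were the opposite sense found, the mirror-image catalyst would be used without other change.

Remark: C4 in 6–8, the enol ether geometry in 7–13 and the oxime geometry in 15 are isomer mixtures that converge; the SMILES leave the centre open or show one form.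

**Route**

Step 1
Reactants: 1 pent-1-en-3-one
Product: 2 (Z)-3-(triisopropylsilyloxy)penta-1,3-diene
Conditions: iPr3SiOTf, Et3N, CH2Cl2, 0 °C
Reagents that add atoms: triisopropylsilyl trifluoromethanesulfonate, CC(C)[Si](C(C)C)(C(C)C)OS(=O)(=O)C(F)(F)F
Why: Soft enolisation of the enone by silyl triflate and amine (silyl dienol ether formation) should give the 2-silyloxydiene, the Z enol ether being favoured so that the terminal methyl points outward in the s-cis diene.

Step 2
Reactants: 3 4-methylpent-3-en-1-ol
Product: 4 4-methylpent-3-enal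
Conditions: Dess–Martin periodinane, NaHCO3, CH2Cl2, 0 °C → rt; used crude
Reagents that add atoms: none
Why: Dess–Martin oxidation converts the primary alcohol into the aldehyde under buffered, non-basic conditions, which should keep the β,γ-double bond out of conjugation.

Step 3
Reactants: 4 4-methylpent-3-enal
Product: 5 (2E)-2,6-dimethylhepta-2,5-dienal
Conditions: Ph3P=C(CH3)CHO, toluene, 80 °C
Reagents that add atoms: 2-(triphenylphosphoranylidene)propanal, CC(C=O)=P(c1ccccc1)(c1ccccc1)c1ccccc1
Why: Wittig olefination with the formyl-stabilised ylide is E-selective for trisubstituted enals and needs no added base, so the skipped diene should not isomerise.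

Step 4
Reactants: 2 (Z)-3-(triisopropylsilyloxy)penta-1,3-diene; 5 (2E)-2,6-dimethylhepta-2,5-dienal
Product: 6 Diels–Alder adduct (ring A aldehyde with C2=C3 silyl enol ether)
Conditions: (R)-3,3-diphenyl-1-(2-methylphenyl)tetrahydro-1H,3H-pyrrolo[1,2-c][1,3,2]oxazaborole (20 mol %), HN(SO2CF3)2 (17 mol %), CH2Cl2, −78 → −40 °C
Reagents that add atoms: none
Why: In this Lewis-acid-catalysed Diels–Alder reaction the 2-silyloxy group directs the para regiochemistry (C3–O para to C10), the E geometry of 5 is transferred stereospecifically into the trans relation of C10–CHO and C5–prenyl, and the chiral oxazaborolidinium ion shields one enal face so that the diene adds to the Si face at C10, which sets C5 and C10; C4 forms as an inconsequential epimer mixture.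

Step 5
Reactants: 6 Diels–Alder adduct
Product: 7 methyl enol ether (C10–CH=CH–OCH3)
Conditions: Ph3P(CH2OCH3)Cl, KN(SiMe3)2, THF, 0 °C → rt
Reagents that add atoms: (methoxymethyl)triphenylphosphonium chloride, COC[P+](c1ccccc1)(c1ccccc1)c1ccccc1.[Cl-]
Why: Wittig methoxymethylenation homologates the non-enolisable neopentyl aldehyde by one carbon (C8) while the base-stable silyl enol ether is untouched.

Step 6
Reactants: 7 methyl enol ether
Product: 8 C3 ketone (C4 epimer mixture)
Conditions: Bu4NF, AcOH, THF, 0 °C
Reagents that add atoms: none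
Why: Fluoride cleaves the Si–O bond of the silyl enol ether and acetic acid protonates the enolate, releasing the C3 ketone without touching the acid-labile methyl enol ether.

Step 7
Reactants: 8 C3 ketone
Product: 10 α-ketol (C3 ketone; C4–OH trans to the prenyl chain), via hydroperoxide 9 (not isolated)
Conditions: O2 (1 atm), KOtBu, P(OEt)3, THF/t-BuOH, −20 °C
Reagents that add atoms: dioxygen, O=O
Why: In this enolate autoxidation with in situ phosphite reduction (the classical hydroxylation of a tertiary ketone α-carbon) the equilibrating, more substituted C3–C4 enolate is oxygenated, and O2 should approach anti to the adjacent C5 prenyl group and the C10 methyl, placing C4–OH trans to the prenyl chain from either C4 epimer of 8.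

Step 8
Reactants: 10 α-ketol
Product: 11 trans-3,4-diol
Conditions: Me4NBH(OAc)3, MeCN/AcOH (10:1), −30 °C
Reagents that add atoms: none
Why: In this hydroxyl-directed triacetoxyborohydride reduction (Saksena–Evans) the C4 alkoxyborohydride delivers hydride intramolecularly to C3 on the face of the C4 oxygen, setting the C3 carbinol trans to C4–OH; the cold, weakly acidic medium should leave the enol ether intact.

Step 9
Reactants: 11 trans-3,4-diol
Product: 12 C3 tert-butyldimethylsilyl ether
Conditions: t-BuMe2SiOTf (1.05 equiv), 2,6-lutidine, CH2Cl2, −78 °C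
Reagents that add atoms: tert-butyldimethylsilyl trifluoromethanesulfonate, CC(C)(C)[Si](C)(C)OS(=O)(=O)C(F)(F)F
Why: Silylation with silyl triflate and lutidine at low temperature is selective for the secondary C3 hydroxyl over the tertiary C4 hydroxyl.

Step 10
Reactants: 12 C3 silyl ether
Product: 13 C4 acetate
Conditions: LiN(SiMe3)2, THF, −78 °C; Ac2O, −78 → 0 °C
Reagents that add atoms: acetic anhydride, CC(=O)OC(C)=O
Why: Acylation of the preformed lithium alkoxide overcomes the hindrance of the tertiary C4 alcohol, and the acetate is placed now because the later C11 carbinol could not be told apart from C4–OH.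

Step 11
Reactants: 13 C4 acetate
Product: 15 aldoxime (cycloaddition precursor), via aldehyde 14 (not isolated)
Conditions: NH2OH·HCl, THF/H2O (4:1), rt; then NaOAc
Reagents that add atoms: hydroxylamine hydrochloride, NO.Cl
Why: Acid-catalysed enol ether hydrolysis in the presence of excess hydroxylamine traps aldehyde 14 as the oxime as it forms (condensation), so the aldehyde never accumulates and cannot undergo a carbonyl-ene cyclisation onto the prenyl alkene.

Step 12
Reactants: 15 aldoxime
Product: 18 isoxazoline-fused trans-decalin, via hydroximoyl chloride 16 (not isolated), via nitrile oxide 17 (not isolated)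
Conditions: NaOCl (aq.), CH2Cl2 (0.01 M), 0 °C → rt
Reagents that add atoms: none
Why: Hypochlorite chlorinates the aldoxime to hydroximoyl chloride 16, which loses HCl at the interface to give nitrile oxide 17, and this dipole adds to the tethered C7=C11 alkene in a concerted suprafacial (3+2) cycloaddition. The closest known reaction type is the intramolecular nitrile oxide–alkene cycloaddition used to build cyclohexane-fused 2-isoxazolines. Ring B closes in the 6-exo mode through the C7–C8 bond (C11 stays outside the carbocycle), and the isoxazoline closes as the five-membered cycloaddition ring through the O–C11 bond. The one new stereocenter, C7, is controlled by the chair-like transition state in which both arms are equatorial on ring A, so the C7–C11 bond ends equatorial and C7–H axial, while the trans ring fusion is inherited from C5 and C10. The step needs regioselectivity (carbon to C7, oxygen to C11), secured by the tether, which would force the other orientation into a strained bridged ring, and by the normal preference of the dipole oxygen for the more substituted alkene carbon; it also needs to outrun dimerisation to the furoxan, which high dilution and the neopentyl position of the dipole should ensure. The equatorial C3 silyl ether and C4 acetate bias ring A toward the conformer with both arms equatorial.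

Step 13
Reactants: 18 isoxazoline
Product: 20 β-hydroxy ketone (C8 ketone; C11 carbinol), via β-hydroxy imine 19 (not isolated)
Conditions: H2 (1 atm), Raney Ni, B(OH)3, MeOH/H2O (5:1), rt
Reagents that add atoms: water, O
Why: Raney Ni hydrogenolysis of the N–O bond in boric acid buffer gives β-hydroxy imine 19, which is hydrolysed in situ to the β-hydroxy ketone without retro-aldol cleavage or dehydration; acetate and silyl ether are inert.

Step 14
Reactants: 20 β-hydroxy ketone
Product: 21 C6=C7 enone (11-hydroxy-6-en-8-one)
Conditions: IBX (2-iodoxybenzoic acid, 3 equiv), DMSO/fluorobenzene (1:2), 65 °C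
Reagents that add atoms: none
Why: IBX dehydrogenates ketones through the enol, and since C10 is quaternary only enolisation toward C7 can lead to an enone, so the C6=C7 bond should form regiospecifically and erase the C7 stereocenter; the tertiary alcohol, acetate and silyl ether are not oxidised.

Step 15
Reactants: 21 C6=C7 enone
Product: 22 C3 alcohol
Conditions: HF·pyridine, pyridine, THF, 0 °C → rt
Reagents that add atoms: none
Why: Acidic fluoride desilylation cleaves the hindered secondary silyl ether while avoiding the alkoxide that would trigger O4→O3 acetyl migration or attack the enone.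

Step 16
Reactants: 23 tiglic acid
Product: 24 (E)-2-methylbut-2-en-1-ol
Conditions: LiAlH4, Et2O, 0 °C
Reagents that add atoms: none
Why: Hydride reduction of the carboxylic acid proceeds in 1,2-fashion and leaves the trisubstituted E-alkene intact.

Step 17
Reactants: 24 (E)-2-methylbut-2-en-1-ol
Product: 25 ((2R,3R)-2,3-dimethyloxiran-2-yl)methanol
Conditions: Ti(OiPr)4 (10 mol %), D-(−)-diethyl tartrate (12 mol %), t-BuOOH, 4 Å molecular sieves, CH2Cl2, −20 °C; non-aqueous work-up
Reagents that add atoms: tert-butyl hydroperoxide, CC(C)(C)OO
Why: In the Sharpless asymmetric epoxidation the titanium–(D)-tartrate complex delivers oxygen to one face of the E-allylic alcohol, which should give the (2R,3R)-epoxy alcohol with the two methyl groups cis (syn addition).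

Step 18
Reactants: 25 ((2R,3R)-2,3-dimethyloxiran-2-yl)methanol
Product: 27 (2S,3R)-2,3-dimethyloxirane-2-carboxylic acid, via epoxy aldehyde 26 (not isolated)
Conditions: RuCl3·xH2O (2 mol %), NaIO4, MeCN/EtOAc/H2O, 0 °C
Reagents that add atoms: water, O
Why: RuO4-catalysed oxidation takes the primary alcohol through aldehyde 26 and its hydrate to the acid without opening the epoxide; the stereocenters are untouched and the C2 descriptor changes only through CIP priority.

Step 19
Reactants: 27 (2S,3R)-2,3-dimethyloxirane-2-carboxylic acid; 22 C3 alcohol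
Product: 29 target CNP0219255.6, via mixed anhydride 28 (not isolated)
Conditions: 2,4,6-Cl3C6H2COCl, Et3N, toluene, rt; then 22, 4-(dimethylamino)pyridine, toluene, rt
Reagents that add atoms: none
Why: In the Yamaguchi esterification the mixed anhydride 28 is attacked at the epoxy acyl carbon by the secondary C3–OH under acyl-transfer catalysis, the tertiary C11–OH being too hindered to compete.

**Compound list**

1 | pent-1-en-3-one | CCC(=O)C=C | starting material
2 | (Z)-3-(triisopropylsilyloxy)penta-1,3-diene | C/C=C(/C=C)O[Si](C(C)C)(C(C)C)C(C)C | intermediate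
3 | 4-methylpent-3-en-1-ol | CC(C)=CCCO | starting material
4 | 4-methylpent-3-enal | CC(C)=CCC=O | intermediate
5 | (2E)-2,6-dimethylhepta-2,5-dienal | CC(C)=CC/C=C(\C)C=O | intermediate
6 | (5S,10S) Diels–Alder adduct: cyclohexene ring A with C2=C3 triisopropylsilyl enol ether, C4–CH3 (epimer mixture), C5 prenyl, C10 bearing CH3 and CHO, CHO trans to prenyl | CC1C(O[Si](C(C)C)(C(C)C)C(C)C)=CC[C@](C)(C=O)[C@H]1CC=C(C)C | intermediate
7 | (5S,10S) methyl enol ether: as 6 with C10–CH=CH–OCH3 (E/Z mixture) in place of CHO | CC1C(O[Si](C(C)C)(C(C)C)C(C)C)=CC[C@](C)(C=COC)[C@H]1CC=C(C)C | intermediate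
8 | (5S,10S) C3 ketone: 2-methylcyclohexanone ring A (C4 epimer mixture) with C5 prenyl and C10 CH3 and CH=CH–OCH3 | CC1C(=O)CC[C@](C)(C=COC)[C@H]1CC=C(C)C | intermediate
9 | C4 hydroperoxide of 8 (OOH trans to prenyl) | OO[C@]1(C)C(=O)CC[C@](C)(C=COC)[C@H]1CC=C(C)C | intermediate (not isolated)
10 | (4S,5R,10R) α-ketol: C3 ketone, C4 bearing OH (trans to prenyl) and CH3 | O[C@]1(C)C(=O)CC[C@](C)(C=COC)[C@H]1CC=C(C)C | intermediate
11 | (3S,4S,5R,10R) trans-3,4-diol | O[C@]1(C)[C@@H](O)CC[C@](C)(C=COC)[C@H]1CC=C(C)C | intermediate
12 | (3S,4S,5R,10R) C3 tert-butyldimethylsilyl ether, C4–OH free | O[C@]1(C)[C@@H](O[Si](C)(C)C(C)(C)C)CC[C@](C)(C=COC)[C@H]1CC=C(C)C | intermediate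
13 | (3S,4S,5R,10R) C4 acetate, C3 silyl ether, C10 methoxyvinyl arm | CC(=O)O[C@]1(C)[C@@H](O[Si](C)(C)C(C)(C)C)CC[C@](C)(C=COC)[C@H]1CC=C(C)C | intermediate
14 | aldehyde: as 13 with C10–CH2–CHO | CC(=O)O[C@]1(C)[C@@H](O[Si](C)(C)C(C)(C)C)CC[C@](C)(CC=O)[C@H]1CC=C(C)C | intermediate (not isolated)
15 | (3S,4S,5R,10R) aldoxime: ring A with C3–OTBS, C4–OAc and C4–CH3, C5 prenyl, C10 CH3 and CH2CH=NOH, arms trans (E oxime shown) | CC(=O)O[C@]1(C)[C@@H](O[Si](C)(C)C(C)(C)C)CC[C@](C)(C/C=N/O)[C@H]1CC=C(C)C | intermediate
16 | hydroximoyl chloride of 15 | CC(=O)O[C@]1(C)[C@@H](O[Si](C)(C)C(C)(C)C)CC[C@](C)(CC(Cl)=NO)[C@H]1CC=C(C)C | intermediate (not isolated)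
17 | nitrile oxide (C8) | CC(=O)O[C@]1(C)[C@@H](O[Si](C)(C)C(C)(C)C)CC[C@](C)(CC#[N+][O-])[C@H]1CC=C(C)C | intermediate (not isolated)
18 | (3S,4S,5R,7S,10R) trans-decalin-fused 2-isoxazoline (C8=N–O–C11, C7–H axial) | CC(=O)O[C@]1(C)[C@@H](O[Si](C)(C)C(C)(C)C)CC[C@]2(C)CC3=NOC(C)(C)[C@H]3C[C@H]21 | intermediate
19 | β-hydroxy imine (C8=NH, C11–OH) | CC(=O)O[C@]1(C)[C@@H](O[Si](C)(C)C(C)(C)C)CC[C@]2(C)CC(=N)[C@@H](C(C)(C)O)C[C@H]21 | intermediate (not isolated)
20 | (3S,4S,5R,7R,10R) β-hydroxy ketone (C8 ketone, C7–H, C11–OH) | CC(=O)O[C@]1(C)[C@@H](O[Si](C)(C)C(C)(C)C)CC[C@]2(C)CC(=O)[C@@H](C(C)(C)O)C[C@H]21 | intermediate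
21 | (3S,4S,5R,10R) 4-acetoxy-3-silyloxy-11-hydroxyeudesm-6-en-8-one | CC(=O)O[C@]1(C)[C@@H](O[Si](C)(C)C(C)(C)C)CC[C@]2(C)CC(=O)C(C(C)(C)O)=C[C@H]21 | intermediate
22 | (3S,4S,5R,10R) 4-acetoxy-3,11-dihydroxyeudesm-6-en-8-one | CC(=O)O[C@]1(C)[C@@H](O)CC[C@]2(C)CC(=O)C(C(C)(C)O)=C[C@H]21 | intermediate
23 | tiglic acid | C/C=C(\C)C(=O)O | starting material
24 | (E)-2-methylbut-2-en-1-ol | C/C=C(\C)CO | intermediate
25 | ((2R,3R)-2,3-dimethyloxiran-2-yl)methanol | OC[C@@]1(C)O[C@@H]1C | intermediate
26 | (2S,3R)-2,3-dimethyloxirane-2-carbaldehyde | O=C[C@@]1(C)O[C@@H]1C | intermediate (not isolated)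
27 | (2S,3R)-2,3-dimethyloxirane-2-carboxylic acid | OC(=O)[C@@]1(C)O[C@@H]1C | intermediate
28 | mixed anhydride of 27 with 2,4,6-trichlorobenzoic acid | O=C(OC(=O)[C@@]1(C)O[C@@H]1C)c1c(Cl)cc(Cl)cc1Cl | intermediate (not isolated)
29 | CNP0219255.6: (3S,4S,5R,10R) 4-acetoxy-11-hydroxy-8-oxoeudesm-6-en-3-yl (2S,3R)-2,3-dimethyloxirane-2-carboxylate | CC(=O)O[C@]1(C)[C@@H](OC(=O)[C@@]2(C)O[C@@H]2C)CC[C@]2(C)CC(=O)C(C(C)(C)O)=C[C@H]21 | target

**Step count**

Total: 19 steps. Longest linear sequence: 15 steps (from 3 through steps 2–15 and 19).

**Steps most likely to fail**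

Highest risk, step 14 (dehydrogenation): enolisation toward the hindered C7 methine may be slow, so that thermal dehydration of the tertiary carbinol or retro-aldol loss of acetone outruns the oxidation. The fallback is a Saegusa–Ito sequence at room temperature with the carbinol masked. It sets out from 20: silylation with Me3SiOTf and Et3N under equilibrating conditions should give the bis-trimethylsilyl derivative F1, in which C7=C8 is a trimethylsilyl enol ether and C11 carries OSiMe3. Pd(OAc)2 in MeCN should then give the C11-O-trimethylsilyl enone F2; any C8=C9 enol ether cannot eliminate and returns 20 on work-up for recycling. HF·pyridine in THF then removes both silyl groups, and the route is rejoined at 22.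

Second, step 4 (asymmetric Diels–Alder reaction): the trisubstituted enal may react too slowly with the 1-methyl-substituted diene at the low temperature needed for facial control, the skipped double bond may migrate under acid, or facial discrimination may be poor. The fallback gives up catalytic induction. It sets out from 2 and 5: cycloaddition promoted by stoichiometric MeAlCl2 in CH2Cl2 at −78 °C should give the racemic adduct, which is resolved by preparative chromatography on a chiral stationary phase. The mirror-image adduct F3 is discarded and the route is rejoined at 6.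

Third, step 7 (enolate oxygenation): oxygen may be taken up at the less substituted C2 enolate, over-oxidation to a diketone may occur, or attack may come syn to the prenyl chain. The fallback blocks C2 before the hydroxylation. It sets out from 7: Saegusa–Ito oxidation with Pd(OAc)2 in MeCN should give the C1=C2 enone F4, in which C4–H is the only enolisable position. Deprotonation with LiN(iPr)2 at −78 °C and oxidation of the enolate with 2-(phenylsulfonyl)-3-phenyloxaziridine should give the α'-hydroxy enone F5. Conjugate reduction with [(Ph3P)CuH]6 returns the route at 10.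

Further compounds
F1 | step 14 | bis-trimethylsilyl derivative of 20 (C7=C8 silyl enol ether, C11–OSiMe3) | CC(=O)O[C@]1(C)[C@@H](O[Si](C)(C)C(C)(C)C)CC[C@]2(C)CC(O[Si](C)(C)C)=C(C(C)(C)O[Si](C)(C)C)C[C@H]21
F2 | step 14 | C11-O-trimethylsilyl enone (C11 silyl ether of 21) | CC(=O)O[C@]1(C)[C@@H](O[Si](C)(C)C(C)(C)C)CC[C@]2(C)CC(=O)C(C(C)(C)O[Si](C)(C)C)=C[C@H]21
F3 | step 4 | mirror-image adduct (enantiomer of 6) | CC1C(O[Si](C(C)C)(C(C)C)C(C)C)=CC[C@@](C)(C=O)[C@@H]1CC=C(C)C
F4 | step 7 | C1=C2 enone (cyclohex-2-enone ring A with C4–CH3, C5 prenyl, C10 CH3 and methoxyvinyl) | CC1C(=O)C=C[C@](C)(C=COC)[C@H]1CC=C(C)C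
F5 | step 7 | α'-hydroxy enone (C4–OH trans to prenyl) | O[C@]1(C)C(=O)C=C[C@](C)(C=COC)[C@H]1CC=C(C)C
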